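**The pitfall.** A short charge of partner, the limiting reagent, looks like a yield already written down, and it tempts one to count much of it as product by the end. But a charge says how much partner stands in the flask, not how much of it has reacted within the time.

| setting | winter | dusk | autumn | north | south-east | west | north-west | south-west |
|---|---|---|---|---|---|---|---|---|
| substrate | 10 mM | 10 mM | 10 mM | 10 mM | 10 mM | 10 mM | 10 mM | 10 mM |
| partner | 0.042 equiv | 0.36 equiv | 3.5 equiv | 0.0400 equiv | 0.120 equiv | 0.300 equiv | 1.00 equiv | 3.00 equiv |
| remark | run made earlier | run made earlier | run made earlier |  |  |  |  |  |
| time |  |  |  | 2.0 h | 2.0 h | 2.0 h | 2.0 h | 2.0 h |

- winter (time / min: product / %): 5.00: 0; 10.0: 0; 15.0: 1; 30.0: 0; 60.0: 0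
- dusk (time / min: product / %): 5.00: 0; 10.0: 2; 15.0: 0; 30.0: 2; 60.0: 7
- autumn (time / min: product / %): 12.0: 0; 25.0: 8; 40.0: 14; 50.0: 19; 60.0: 25

(standard deviation of a reading: 2 percentage points)

- the numbers in the tables scatter with a standard deviation of 2 percentage points
- steps that have been proposed: substrate -> intermediate; partner + intermediate <-> product
- "hardly changes" means that all values lie within two and a half points (for a concentration: within two and a half percent of the largest)

1. amount of product at the end, in percent of the substrate charged for north, south-east, west, north-west, south-west, in this order
2. the course of these numbers from the first flask to the last (falls all the way / hardly changes / rises, then falls / rises all the way / falls, then rises)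

**Counting turnovers.** On the proposed steps, substrate turns into intermediate without partner, and then partner meets intermediate to give product. The forward rate of that second step is a rate constant times partner times intermediate. So the chance per minute for one partner molecule is the rate constant times intermediate, and the partner charge enters it through the intermediate that partner itself consumes. That suggests counting per partner molecule rather than per flask.

**What the readings give.** Dusk reads 7% at 60.0 min against a scatter of 2 percentage points, and winter reads 0%, so neither gives a count worth carrying. Autumn stands clear of the scatter: it gains 17 points between 25.0 min and 60.0 min. My own straight line through those readings, carried on to 2.0 h, stands at 54.1% of the substrate. Spread over the 3.5 equiv of partner, that gives the partner share, the fraction of the charged partner turned into product by 2.0 h: 15.5%.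

**The row.** Holding the share at the value read from autumn, product in percent of substrate is equivalents times share. My reckoning gives 0.619%, 1.86%, 4.64%, 15.5% and 46.5%, rising along the row.

**The forecast.** It gives 2%, 6%, 13%, 30% and 40%, rises all the way, on the ground that “Low-partner flasks therefore consume about half their partner”, which puts north higher than my reckoning does.

**The flasks.** Product ends at 0.893%, 2.65%, 6.44%, 19.4% and 44.3%, and the course rises all the way.

    substrate → intermediate (k = 0.0215 min⁻¹)
    partner + intermediate ⇌ product (K = 56.6 M⁻¹, k = 0.501 M⁻¹ min⁻¹)

**The count again.** North ends with 78% of its partner left, and its product amounts to 22.3% of its partner charge, more than the carried share of 15.5%. South-west is the second test: its 3.00 equiv times 15.5% gives 46.5%, and the flask holds 44.3% of product.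

(The readings stem from a simulated flask for an exercise.)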